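## Retrosynthetic overview

1. The target comes from its nona-O-benzyl ether by hydrogenolysis alone. Both gallate esters are carried from the start, so no late selective acylation is needed.
2. C2 and C3 come from one asymmetric double reduction, modelled on anthocyanidin reductase, of the fully substituted flavylium salt (benzylated delphinidin 3,5-digallate). It sets the 2,3-cis relationship and the absolute configuration together.
3. Ring C is the only ring made. It closes by O1–C2 attack within an open-chain C6–C3–C6 chalcone (chalcone, then hemiketal, then flavylium), and the chalcone forms in the same flask by a C3–C4 aldol condensation.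
4. The two halves are a 2-O-aroylphloroglucinaldehyde, which fixes the 5-ester/7-OH pattern, and an ω-aroyloxyacetophenone, which brings the 3-ester.
5. Rings A and B and both galloyl rings are bought, as phloroglucinaldehyde and tri-O-benzylgallic acid (used three times).

Assumption: tri-O-benzylgallic acid and phloroglucinaldehyde are bought as catalogue chemicals, and the ligand enantiomer that gives the (2R,3R) series in step 5 is not assigned in advance; the sense of induction is checked on the first run by chiral HPLC and optical rotation, and both enantiomers of the ligand are equally available.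

## Route

Step 1
Reactants: 1 3,4,5-tris(benzyloxy)benzoic acid
Product: 2 3,4,5-tris(benzyloxy)benzoyl chloride
Conditions: (COCl)2 (1.3 equiv), DMF (cat.), CH2Cl2, 0 °C to rt, 2 h; concentrate
Reagents that add atoms: oxalyl chloride, O=C(Cl)C(=O)Cl
Why: DMF-catalysed (Vilsmeier-type) acid chloride formation, in which benzyl aryl ethers are inert and everything else leaves as gas, so crude 2 serves both branches.

Step 2
Reactants: 2 3,4,5-tris(benzyloxy)benzoyl chloride; 1 3,4,5-tris(benzyloxy)benzoic acid
Product: 4 2-oxo-2-[3,4,5-tris(benzyloxy)phenyl]ethyl 3,4,5-tris(benzyloxy)benzoate, via diazoketone 3 (not isolated)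
Conditions: Me3SiCHN2 (2.0 equiv), MeCN/THF 1:1, 0 °C to rt, 6 h; concentrate; then 1 (1.0 equiv), Cu(acac)2 (5 mol %), CH2Cl2, reflux, 2 h
Reagents that add atoms: (trimethylsilyl)diazomethane, C[Si](C)(C)C=[N+]=[N-]
Why: Arndt–Eistert-type acylation of the diazo carbon (chloride takes off the silyl group) gives the aryl diazomethyl ketone, whose copper carbenoid undergoes O–H insertion into the carboxylic acid faster than Wolff rearrangement, a standard entry to α-acyloxy ketones that creates no stereocentre.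

Step 3
Reactants: 5 2,4,6-trihydroxybenzaldehyde; 2 3,4,5-tris(benzyloxy)benzoyl chloride
Product: 6 2-formyl-3,5-dihydroxyphenyl 3,4,5-tris(benzyloxy)benzoate
Conditions: KOH (1.0 equiv), H2O/acetone 1:2, N2, 0 °C; 2 (1.0 equiv) in acetone added over 1 h
Reagents that add atoms: none
Why: Schotten–Baumann O-acylation with one equivalent of base, which on phloroglucinaldehyde is known from the classical 2-O-benzoyl and 2-O-glycosyl derivatives to functionalise an ortho oxygen, because the most acidic 4-OH stays as the delocalised, weakly nucleophilic phenoxide and the other ortho OH stays chelated to the formyl group; no stereocentre is involved.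

Step 4
Reactants: 4 2-oxo-2-[3,4,5-tris(benzyloxy)phenyl]ethyl 3,4,5-tris(benzyloxy)benzoate; 6 2-formyl-3,5-dihydroxyphenyl 3,4,5-tris(benzyloxy)benzoate
Product: 8 7-hydroxy-2-[3,4,5-tris(benzyloxy)phenyl]-3,5-bis{[3,4,5-tris(benzyloxy)benzoyl]oxy}chromenylium chloride, via chalcone 7 (not isolated)
Conditions: dry HCl (g, sat.), EtOAc, 0 °C, 2 h, then 4 °C, 48 h; Et2O/hexane, filter under N2
Reagents that add atoms: hydrogen chloride, Cl
Why: Acid-catalysed crossed aldol condensation (Robinson anthocyanidin synthesis) joins C3 to C4, and chalcone 7 then closes ring C as chalcones do in the plant, by attack of the A-ring phenol oxygen on C2, the hemiketal losing water to the aromatic flavylium ion that precipitates as its chloride; only one ortho OH is free, so the 5-ester/7-OH pattern is fixed, and no stereocentre is formed.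

Step 5
Reactants: 8 7-hydroxy-2-[3,4,5-tris(benzyloxy)phenyl]-3,5-bis{[3,4,5-tris(benzyloxy)benzoyl]oxy}chromenylium chloride
Product: 10 (2R,3R)-7-hydroxy-2-[3,4,5-tris(benzyloxy)phenyl]-3,4-dihydro-2H-chromene-3,5-diyl bis[3,4,5-tris(benzyloxy)benzoate], via flav-2-ene 9 (not isolated)
Conditions: [Ir(cod)Cl]2 (2 mol %), the appropriate enantiomer of SEGPHOS (4.4 mol %), H2 (50 bar), CH2Cl2/toluene 1:1, 30 °C, 24 h
Reagents that add atoms: none
Why: Proposed new method: asymmetric ionic hydrogenation of a flavylium salt that copies anthocyanidin reductase, in which the trivalent iridium hydride formed from [Ir(cod)Cl]2, the bisphosphine and H2 delivers hydride to the less shielded C4 to give achiral flav-2-ene 9 and HCl, the HCl reprotonates the enol ether reversibly at C3 to a 2-aryl oxocarbenium ion whose 3-acyloxy group sits pseudoaxial to avoid allylic strain with the coplanar aryl group, and the chiral hydride reduces one of the two rapidly interconverting enantiomeric cations at C2 anti to that group (dynamic kinetic resolution), so that C2 and C3 are set together as 2,3-cis (direct syn addition of H2 to 9 gives the same relative configuration); the closest known reaction types are the iridium/bisphosphine asymmetric hydrogenation of 2,3-disubstituted quinolinium and pyridinium halides to cis products and the iridium-catalysed asymmetric hydrogenation of 2-aryl-4H-chromenes.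

Step 6
Reactants: 10 (2R,3R)-7-hydroxy-2-[3,4,5-tris(benzyloxy)phenyl]-3,4-dihydro-2H-chromene-3,5-diyl bis[3,4,5-tris(benzyloxy)benzoate]
Product: 11 (2R,3R)-epigallocatechin 3,5-digallate
Conditions: H2 (1 atm), Pd(OH)2/C (20 wt %), THF/MeOH 4:1, rt, 6 h; filter under N2
Reagents that add atoms: none
Why: Heterogeneous hydrogenolysis of the nine benzyl aryl ethers under neutral conditions, the usual end game for galloylated catechins, leaves the alkyl and aryl gallate esters, the C2–O1 bond and both stereocentres untouched because no acid, base or heat is applied.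

## Compound list

1 | 3,4,5-tris(benzyloxy)benzoic acid | OC(=O)c1cc(OCc2ccccc2)c(OCc2ccccc2)c(OCc2ccccc2)c1 | starting material
2 | 3,4,5-tris(benzyloxy)benzoyl chloride | ClC(=O)c1cc(OCc2ccccc2)c(OCc2ccccc2)c(OCc2ccccc2)c1 | intermediate
3 | 2-diazo-1-[3,4,5-tris(benzyloxy)phenyl]ethan-1-one (not isolated) | [N-]=[N+]=CC(=O)c1cc(OCc2ccccc2)c(OCc2ccccc2)c(OCc2ccccc2)c1 | intermediate
4 | 2-oxo-2-[3,4,5-tris(benzyloxy)phenyl]ethyl 3,4,5-tris(benzyloxy)benzoate | O=C(COC(=O)c1cc(OCc2ccccc2)c(OCc2ccccc2)c(OCc2ccccc2)c1)c1cc(OCc2ccccc2)c(OCc2ccccc2)c(OCc2ccccc2)c1 | intermediate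
5 | 2,4,6-trihydroxybenzaldehyde (phloroglucinaldehyde) | O=Cc1c(O)cc(O)cc1O | starting material
6 | 2-formyl-3,5-dihydroxyphenyl 3,4,5-tris(benzyloxy)benzoate | O=Cc1c(O)cc(O)cc1OC(=O)c1cc(OCc2ccccc2)c(OCc2ccccc2)c(OCc2ccccc2)c1 | intermediate
7 | 2-[(1E)-3-oxo-2-{[3,4,5-tris(benzyloxy)benzoyl]oxy}-3-[3,4,5-tris(benzyloxy)phenyl]prop-1-en-1-yl]-3,5-dihydroxyphenyl 3,4,5-tris(benzyloxy)benzoate (chalcone with ring A cis to the ketone, not isolated) | O=C(Oc1cc(O)cc(O)c1/C=C(\C(=O)c1cc(OCc2ccccc2)c(OCc2ccccc2)c(OCc2ccccc2)c1)OC(=O)c1cc(OCc2ccccc2)c(OCc2ccccc2)c(OCc2ccccc2)c1)c1cc(OCc2ccccc2)c(OCc2ccccc2)c(OCc2ccccc2)c1 | intermediate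
8 | 7-hydroxy-2-[3,4,5-tris(benzyloxy)phenyl]-3,5-bis{[3,4,5-tris(benzyloxy)benzoyl]oxy}chromenylium chloride (nona-O-benzyl delphinidin 3,5-digallate chloride) | [Cl-].O=C(Oc1cc(O)cc2[o+]c(-c3cc(OCc4ccccc4)c(OCc4ccccc4)c(OCc4ccccc4)c3)c(OC(=O)c3cc(OCc4ccccc4)c(OCc4ccccc4)c(OCc4ccccc4)c3)cc12)c1cc(OCc2ccccc2)c(OCc2ccccc2)c(OCc2ccccc2)c1 | intermediate
9 | 7-hydroxy-2-[3,4,5-tris(benzyloxy)phenyl]-4H-chromene-3,5-diyl bis[3,4,5-tris(benzyloxy)benzoate] (flav-2-ene, not isolated) | O=C(Oc1cc(O)cc2OC(c3cc(OCc4ccccc4)c(OCc4ccccc4)c(OCc4ccccc4)c3)=C(OC(=O)c3cc(OCc4ccccc4)c(OCc4ccccc4)c(OCc4ccccc4)c3)Cc12)c1cc(OCc2ccccc2)c(OCc2ccccc2)c(OCc2ccccc2)c1 | intermediate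
10 | (2R,3R)-7-hydroxy-2-[3,4,5-tris(benzyloxy)phenyl]-3,4-dihydro-2H-chromene-3,5-diyl bis[3,4,5-tris(benzyloxy)benzoate] (2,3-cis) | O=C(Oc1cc(O)cc2c1C[C@@H](OC(=O)c1cc(OCc3ccccc3)c(OCc3ccccc3)c(OCc3ccccc3)c1)[C@@H](c1cc(OCc3ccccc3)c(OCc3ccccc3)c(OCc3ccccc3)c1)O2)c1cc(OCc3ccccc3)c(OCc3ccccc3)c(OCc3ccccc3)c1 | intermediate
11 | (2R,3R)-epigallocatechin 3,5-digallate | O=C(Oc1cc(O)cc2c1C[C@@H](OC(=O)c1cc(O)c(O)c(O)c1)[C@@H](c1cc(O)c(O)c(O)c1)O2)c1cc(O)c(O)c(O)c1 | target

## Step count and risks

Total step count: 6. Longest linear sequence: 5 (steps 1, 2, 4, 5, 6; the branch through steps 1, 3, 4, 5, 6 is equally long).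

**Step 5 (asymmetric double reduction of the flavylium salt) carries the most risk.** The tetrasubstituted enol ester stage may stall or give low ee. The fallback sets out from 8 and comes back at 10, and it gives up catalyst control of the absolute configuration.
- One equivalent of Hantzsch ester (diethyl 2,6-dimethyl-1,4-dihydropyridine-3,5-dicarboxylate) in CH2Cl2 at rt puts hydride on C4, and flav-2-ene 9 is isolated.
- Compound 9 is hydrogenated with the achiral [Ir(cod)(PCy3)(py)]PF6 (5 mol %, H2 50 bar, CH2Cl2). This catalyst is suited to tetrasubstituted alkenes and is steered by the ester carbonyl.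
- Syn addition can then give only the racemic 2,3-cis flavan, a 1:1 mixture of 10 and its (2S,3S)-enantiomer F1.
- The two are separated by preparative chiral supercritical-fluid chromatography on an amylose carbamate phase, and 10 goes on to step 6.

**Step 4 (flavylium condensation) is the second risk.** The two equivalents of water released under HCl may cleave the activated 3-O-ester, or the hindered aldehyde may react sluggishly. The fallback sets out from 4 and 6 and comes back at 8. It replaces the protic one-pot condensation by a directed Mukaiyama aldol addition under water-free conditions.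
- Me3SiOTf (3.3 equiv) and iPr2NEt (3.5 equiv) in CH2Cl2 at 0 °C convert 4 into the (Z)-trimethylsilyl enol ether F2 and 6 into the bis(trimethylsilyl) ether F3 in the same flask.
- The excess Me3SiOTf joins them to the tris-silylated aldol adduct F4. It forms as a diastereomer mixture, and both centres vanish in the next operation.
- Isolated F4 is treated with dry HCl in EtOAc/Et2O at 0 °C. This removes the silyl groups, eliminates across C3–C4 and closes ring C to 8.
- Only half an equivalent of water is released instead of two.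

**Step 3 (regioselective monoacylation) is the third risk.** The bulky, lipophilic acid chloride may not reproduce the ortho selectivity known for benzoyl chloride. The fallback sets out from 5 and comes back at 6. It uses a temporary blocking group in place of innate selectivity.
- TBSCl (1.0 equiv) and imidazole in DMF at 0 °C silylate the one hydroxyl that is neither chelated nor flanked by the formyl group. This gives 4-[(tert-butyldimethylsilyl)oxy]-2,6-dihydroxybenzaldehyde F5.
- Its two remaining hydroxyls are equivalent, so acylation with 2 (1.0 equiv, Et3N, CH2Cl2, −20 °C) can give only one monoester. That monoester is 5-[(tert-butyldimethylsilyl)oxy]-2-formyl-3-hydroxyphenyl 3,4,5-tris(benzyloxy)benzoate F6, in which the last OH is chelated and deactivated.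
- Et3N·3HF in THF at 0 °C removes the silyl ether without touching the aryl ester and delivers 6.

## Further compounds

F1 | step 5 | (2S,3S)-7-hydroxy-2-[3,4,5-tris(benzyloxy)phenyl]-3,4-dihydro-2H-chromene-3,5-diyl bis[3,4,5-tris(benzyloxy)benzoate] (enantiomer of 10) | O=C(Oc1cc(O)cc2c1C[C@H](OC(=O)c1cc(OCc3ccccc3)c(OCc3ccccc3)c(OCc3ccccc3)c1)[C@H](c1cc(OCc3ccccc3)c(OCc3ccccc3)c(OCc3ccccc3)c1)O2)c1cc(OCc3ccccc3)c(OCc3ccccc3)c(OCc3ccccc3)c1
F2 | step 4 | (Z)-2-[3,4,5-tris(benzyloxy)phenyl]-2-[(trimethylsilyl)oxy]ethenyl 3,4,5-tris(benzyloxy)benzoate | C[Si](C)(C)O/C(c1cc(OCc2ccccc2)c(OCc2ccccc2)c(OCc2ccccc2)c1)=C\OC(=O)c1cc(OCc2ccccc2)c(OCc2ccccc2)c(OCc2ccccc2)c1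
F3 | step 4 | 2-formyl-3,5-bis[(trimethylsilyl)oxy]phenyl 3,4,5-tris(benzyloxy)benzoate | O=Cc1c(O[Si](C)(C)C)cc(O[Si](C)(C)C)cc1OC(=O)c1cc(OCc2ccccc2)c(OCc2ccccc2)c(OCc2ccccc2)c1
F4 | step 4 | 2-{3-oxo-2-{[3,4,5-tris(benzyloxy)benzoyl]oxy}-3-[3,4,5-tris(benzyloxy)phenyl]-1-[(trimethylsilyl)oxy]propyl}-3,5-bis[(trimethylsilyl)oxy]phenyl 3,4,5-tris(benzyloxy)benzoate (diastereomer mixture) | O=C(Oc1cc(O[Si](C)(C)C)cc(O[Si](C)(C)C)c1C(O[Si](C)(C)C)C(OC(=O)c1cc(OCc2ccccc2)c(OCc2ccccc2)c(OCc2ccccc2)c1)C(=O)c1cc(OCc2ccccc2)c(OCc2ccccc2)c(OCc2ccccc2)c1)c1cc(OCc2ccccc2)c(OCc2ccccc2)c(OCc2ccccc2)c1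
F5 | step 3 | 4-[(tert-butyldimethylsilyl)oxy]-2,6-dihydroxybenzaldehyde | O=Cc1c(O)cc(O[Si](C)(C)C(C)(C)C)cc1O
F6 | step 3 | 5-[(tert-butyldimethylsilyl)oxy]-2-formyl-3-hydroxyphenyl 3,4,5-tris(benzyloxy)benzoate | O=Cc1c(O)cc(O[Si](C)(C)C(C)(C)C)cc1OC(=O)c1cc(OCc2ccccc2)c(OCc2ccccc2)c(OCc2ccccc2)c1
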